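## Retrosynthetic overview

1. Dicitrinone G (13) ⇒ the C2-symmetric 7,7'-methylene-bis(decarboxycitrinin) 12. The lactone is made last, by oxidising C-1 of one of two identical quinone methides (the citrinin → dihydrocitrinone change), not by joining two different halves.
2. 12 ⇒ 2 × phenol A (10) + 2 HC(OEt)3 + CH2O. An aldehyde-level C-1 closes each pyran onto the side-chain OH and dehydrates to the quinone methide; formaldehyde then bridges the two C-7 positions.
3. 10 ⇒ aryl bromide 4 + (2S,3S)-2,3-dimethyloxirane 5. Epoxide opening sets C-4, Mitsunobu inversion sets C-3; one chiral building block serves both halves.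
4. 4 ⇒ 1-bromo-3,5-dimethoxybenzene 1 (formylation, deoxygenation).
5. Ring order: arene bought → both pyran rings (step 6) → one pyran turned into the lactone ring (step 7).

Assumption: (2S,3S)-2,3-dimethyloxirane is bought as the single enantiomer; ring positions of the natural-product halves follow citrinin numbering (C-1, O-2, C-3, C-4, C-4a, C-5 to C-8, C-8a).

## Route

**Step 1**
Reactants: 1 1-bromo-3,5-dimethoxybenzene
Product: 3 2-bromo-4,6-dimethoxybenzaldehyde, via aryliminium chloride 2 (not isolated)
Conditions: POCl3 (1.5 equiv), DMF, 0 → 90 °C; then ice/H2O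
Reagents that add atoms: N,N-dimethylformamide (CN(C)C=O); water (O)
Why: Vilsmeier–Haack formylation attacks the ring carbon next to bromine, which is para to one methoxy group and ortho to the other, and the iminium salt 2 is hydrolysed on work-up; no stereocentre is involved.

**Step 2**
Reactants: 3 2-bromo-4,6-dimethoxybenzaldehyde
Product: 4 1-bromo-3,5-dimethoxy-2-methylbenzene
Conditions: Et3SiH (3 equiv), TFA, CH2Cl2, 0 °C → rt
Reagents that add atoms: none
Why: Ionic hydrogenation reduces the protonated aldehyde and then the o,p-dimethoxy-stabilised benzylic cation by two hydride transfers from silicon, and the aryl bromide is inert to these conditions.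

**Step 3**
Reactants: 4 1-bromo-3,5-dimethoxy-2-methylbenzene; 5 (2S,3S)-2,3-dimethyloxirane
Product: 7 (2S,3S)-3-(3,5-dimethoxy-2-methylphenyl)butan-2-ol, via aryllithium 6 (not isolated)
Conditions: 4 (1.3 equiv), n-BuLi (1.3 equiv), THF, −78 °C; then BF3·OEt2 (1.3 equiv), 5 (1.0 equiv), −78 °C; H2O
Reagents that add atoms: none
Why: Bromine–lithium exchange followed by BF3-assisted SN2 opening of the C2-symmetric trans-epoxide (both carbons equivalent) goes with inversion at the attacked carbon, which sets the benzylic centre as S (the future C-4 of both halves), while the carbinol carbon keeps its S configuration (erythro product).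

**Step 4**
Reactants: 7 (2S,3S)-3-(3,5-dimethoxy-2-methylphenyl)butan-2-ol
Product: 9 (2R,3S)-3-(3,5-dimethoxy-2-methylphenyl)butan-2-ol, via 4-nitrobenzoate ester 8 (not isolated)
Conditions: 4-O2NC6H4CO2H (1.5 equiv), PPh3 (1.5 equiv), DIAD (1.5 equiv), THF, 0 °C → rt; then MeOH, K2CO3, rt
Reagents that add atoms: 4-nitrobenzoic acid (O=C(O)c1ccc(cc1)[N+](=O)[O-])
Why: Mitsunobu inversion (SN2 of 4-nitrobenzoate on the alkoxyphosphonium ion) turns the carbinol centre from S to R to give the threo (2R,3S) pattern of C-3/C-4 in citrinin, and the methanolysis cleaves at the acyl carbon so the new configuration is kept.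

**Step 5**
Reactants: 9 (2R,3S)-3-(3,5-dimethoxy-2-methylphenyl)butan-2-ol
Product: 10 phenol A, (2R,3S)-3-(3,5-dihydroxy-2-methylphenyl)butan-2-ol
Conditions: BBr3 (4 equiv), CH2Cl2, −78 °C → rt; then H2O
Reagents that add atoms: none
Why: Lewis-acid ether cleavage by bromide attack on the O-methyl carbons frees both phenols, while the secondary alcohol sits as a borate until hydrolysis and neither stereocentre is touched.

**Step 6**
Reactants: 10 phenol A, (2R,3S)-3-(3,5-dihydroxy-2-methylphenyl)butan-2-ol (2 equiv)
Product: 12 7,7'-methylenebis(decarboxycitrinin), via decarboxycitrinin 11 (not isolated)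
Conditions: HC(OEt)3 (1.2 equiv), TFA, CH2Cl2, 0 °C → rt; evaporate; then 37% aq. CH2O (0.5 equiv), NaOAc, EtOH/H2O, 40 °C
Reagents that add atoms: triethyl orthoformate (CCOC(OCC)OCC); formaldehyde (C=O)
Why: Orthoformate bound to the secondary alcohol delivers a dialkoxycarbenium ion to the only ring carbon it can reach (oxa-Pictet–Spengler-type Friedel–Crafts formylation), loss of ethanol gives quinone methide 11 as the aldehyde/alcohol condensation does in citrinin biosynthesis, and its C-7, a cyclic vinylogous acid like dimedone, then undergoes Knoevenagel condensation with formaldehyde and Michael addition of a second molecule of 11; no stereocentre is formed or touched.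

**Step 7**
Reactants: 12 7,7'-methylenebis(decarboxycitrinin)
Product: 13 Dicitrinone G
Conditions: NaClO2 (1.0 equiv, slow addition), NaH2PO4 (pH 5–6), 2-methyl-2-butene (10 equiv), t-BuOH/THF/H2O, 0 °C; stop at partial conversion, recycle 12
Reagents that add atoms: sodium chlorite ([Na+].[O-]Cl=O)
Why: Proposed new method: chlorite adds as an O-nucleophile to the electrophilic C-1 of one quinone methide (the carbon where citrinin adds water), the aromatic lactol chlorite ester then fragments with loss of HOCl as in the Pinnick–Lindgren oxidation of phenolic aldehydes and lactols (closest known reaction type) to give the lactone, and at pH 5–6 the product's remaining, more acidic quinone methide should be ionised and no longer electrophilic, which is the basis for stopping after one oxidation; the stereocentres are remote and untouched.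

## Compound list

1 | 1-bromo-3,5-dimethoxybenzene | COc1cc(Br)cc(OC)c1 | starting material
2 | (2-bromo-4,6-dimethoxybenzylidene)dimethyliminium chloride (not isolated) | C[N+](C)=Cc1c(Br)cc(OC)cc1OC.[Cl-] | intermediate
3 | 2-bromo-4,6-dimethoxybenzaldehyde | O=Cc1c(Br)cc(OC)cc1OC | intermediate
4 | 1-bromo-3,5-dimethoxy-2-methylbenzene | Cc1c(Br)cc(OC)cc1OC | intermediate
5 | (2S,3S)-2,3-dimethyloxirane | C[C@@H]1O[C@H]1C | starting material
6 | (3,5-dimethoxy-2-methylphenyl)lithium (not isolated) | [Li]c1cc(OC)cc(OC)c1C | intermediate
7 | (2S,3S)-3-(3,5-dimethoxy-2-methylphenyl)butan-2-ol | C[C@H](O)[C@@H](C)c1cc(OC)cc(OC)c1C | intermediate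
8 | (2R,3S)-3-(3,5-dimethoxy-2-methylphenyl)butan-2-yl 4-nitrobenzoate (not isolated) | C[C@@H](OC(=O)c1ccc(cc1)[N+](=O)[O-])[C@@H](C)c1cc(OC)cc(OC)c1C | intermediate
9 | (2R,3S)-3-(3,5-dimethoxy-2-methylphenyl)butan-2-ol | C[C@@H](O)[C@@H](C)c1cc(OC)cc(OC)c1C | intermediate
10 | phenol A, (2R,3S)-3-(3,5-dihydroxy-2-methylphenyl)butan-2-ol | C[C@@H](O)[C@@H](C)c1cc(O)cc(O)c1C | intermediate
11 | decarboxycitrinin, (3R,4S)-6-hydroxy-3,4,5-trimethyl-3,4-dihydro-8H-isochromen-8-one (not isolated) | CC1=C2C(=CO[C@H](C)[C@H]2C)C(=O)C=C1O | intermediate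
12 | 7,7'-methylenebis[(3R,4S)-6-hydroxy-3,4,5-trimethyl-3,4-dihydro-8H-isochromen-8-one] | CC1=C2C(=CO[C@H](C)[C@H]2C)C(=O)C(CC3=C(O)C(C)=C4C(=CO[C@H](C)[C@H]4C)C3=O)=C1O | intermediate
13 | Dicitrinone G | CC1=C2C(=CO[C@H](C)[C@H]2C)C(=O)C(Cc2c(O)c(C)c3c(c2O)C(=O)O[C@H](C)[C@H]3C)=C1O | target

## Step count and risks

Total step count: 7. Longest linear sequence: 7 (1 → 13).

**Step 7 (mono-oxidation of the symmetric dimer).** The risks are a statistical mixture of 12, 13 and the bis-lactone, and attack of chlorine species on the electron-rich rings. The fallback joins two different halves instead and sets out from 9 and from 11 (isolated after the first stage of step 6). Alcohol 9 is brominated para to a methoxy group (NBS, MeCN, 0 °C) to give (2R,3S)-3-(2-bromo-3,5-dimethoxy-6-methylphenyl)butan-2-ol F1. Treatment with n-BuLi (2.2 equiv, THF, −78 °C), then CO2 and acid, closes (3R,4S)-6,8-dimethoxy-3,4,5-trimethylisochroman-1-one F2. BBr3 gives decarboxydihydrocitrinone F3, whose only free ring position is C-7. Eschenmoser's salt converts it into the Mannich base (3R,4S)-7-[(dimethylamino)methyl]-6,8-dihydroxy-3,4,5-trimethylisochroman-1-one F4. Heating F4 with 11 (dioxane, 100 °C) releases the o-quinone methide, which the nucleophilic C-7 of 11 traps. The fallback comes back to the route at 13.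

**Step 6 (one-pot formylation, cyclisation and dimerisation).** The risks are formylation between the two phenols instead of next to the side chain, over-reaction of 11 with orthoformate, and impurities carried into the dimerisation. The fallback installs C-1 before demethylation and sets out from 9. Rieche formylation (Cl2CHOMe, TiCl4, CH2Cl2, −78 → 0 °C), directed para to a methoxy group, gives 2-[(2S,3R)-3-hydroxybutan-2-yl]-4,6-dimethoxy-3-methylbenzaldehyde F5 (in equilibrium with its lactol). BBr3 then demethylates it, and the hydroxy aldehyde closes and dehydrates. The fallback comes back at 11, now isolated and purified, which is treated with formaldehyde as in the second stage of step 6 to reach 12.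

**Step 4 (Mitsunobu inversion).** The risks are elimination to the styrene and aryl participation giving retention. The fallback sets both centres by syn addition to an alkene and sets out from 4. Suzuki coupling with (Z)-but-2-en-2-ylboronic acid pinacol ester (Pd(dppf)Cl2, K2CO3, dioxane/H2O, 80 °C) gives (E)-1-(but-2-en-2-yl)-3,5-dimethoxy-2-methylbenzene F6. Asymmetric hydroboration follows with IpcBH2 made from (−)-α-pinene (the enantiomer of the reagent that turns 1-phenylcyclopentene into (1S,2R)-trans-2-phenylcyclopentanol), then NaOH/H2O2. The facial sense is to be confirmed against 9 from the main route, with enrichment by crystallisation of the borane adduct if needed. The fallback comes back at 9 and bypasses steps 3 and 4.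

## Further compounds

F1 | step 7 | (2R,3S)-3-(2-bromo-3,5-dimethoxy-6-methylphenyl)butan-2-ol | C[C@@H](O)[C@@H](C)c1c(Br)c(OC)cc(OC)c1C
F2 | step 7 | (3R,4S)-6,8-dimethoxy-3,4,5-trimethylisochroman-1-one | c1c(OC)c(C)c2c(c1OC)C(=O)O[C@H](C)[C@H]2C
F3 | step 7 | decarboxydihydrocitrinone, (3R,4S)-6,8-dihydroxy-3,4,5-trimethylisochroman-1-one | c1c(O)c(C)c2c(c1O)C(=O)O[C@H](C)[C@H]2C
F4 | step 7 | (3R,4S)-7-[(dimethylamino)methyl]-6,8-dihydroxy-3,4,5-trimethylisochroman-1-one | CN(C)Cc1c(O)c(C)c2c(c1O)C(=O)O[C@H](C)[C@H]2C
F5 | step 6 | 2-[(2S,3R)-3-hydroxybutan-2-yl]-4,6-dimethoxy-3-methylbenzaldehyde | C[C@@H](O)[C@@H](C)c1c(C=O)c(OC)cc(OC)c1C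
F6 | step 4 | (E)-1-(but-2-en-2-yl)-3,5-dimethoxy-2-methylbenzene | C/C=C(\C)c1cc(OC)cc(OC)c1C
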